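## Retrosynthetic overview

1. Ring C is opened last at O1–C2. The (2S)-flavanone comes from o-hydroxychalcone 25 by asymmetric oxa-Michael closure, and 25 from acetophenone 22 and ring B aldehyde 24.
2. The acetyl carbon on C4a is introduced ortho to the single free phenol of ring A. That oxygen later becomes O1, so the side chain ends at C8 and not at C6.
3. C3'' (bearing CH3 and CH2OH) comes from an isopropenyl group by ligand-controlled hydroboration; the isopropenyl carbon is the lactol carbon of 12.
4. The strategy rests on ring A carrying at C8 a CH2 group (C1'') that lies ortho to the oxygen on C8a and is bonded to the stereocentre C2''. The C8a–O/C8–CH2 unit is unmasked as an ortho-quinone methide, the enamine of 5-methylhex-4-enal adds at C1'' (forming C1''–C2'' and setting C2''), and the same oxygen closes a temporary chroman-2-ol ring onto C3''.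
5. Ring order: ring A is bought (aldehyde 1); the temporary lactol ring forms in step 5 and is opened in step 6; ring B arrives with 24; ring C forms in step 17.

Key step: step 5

Assumption: the sense of induction written for step 10 is assigned by analogy with simpler alkenes; if a model substrate shows the opposite sense, the ligand antipode is used and nothing else changes. The catalyst pseudoenantiomer in step 17 is the one that gives the configuration drawn, the sense being checked on a model substrate.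

## Route

Step 1
Reactants: 1 2,4,6-trihydroxybenzaldehyde
Product: 2 2-hydroxy-4,6-bis(methoxymethoxy)benzaldehyde
Conditions: MOMCl (2.2 equiv), iPr2NEt, CH2Cl2, 0 °C → rt
Reagents that add atoms: chloromethyl methyl ether, COCCl
Why: Williamson-type acetalisation protects the para and one ortho hydroxyl, while the second ortho hydroxyl, hydrogen-bonded to the formyl group, should stay free.

Step 2
Reactants: 2 2-hydroxy-4,6-bis(methoxymethoxy)benzaldehyde
Product: 3 2-(hydroxymethyl)-3,5-bis(methoxymethoxy)phenol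
Conditions: NaBH4, THF/MeOH, 0 °C
Reagents that add atoms: none
Why: Borohydride reduction of the aldehyde at 0 °C should stop at the salicyl alcohol, which is carried on without storage because trioxygenated benzyl alcohols ionise easily.

Step 3
Reactants: 3 2-(hydroxymethyl)-3,5-bis(methoxymethoxy)phenol
Product: 4 3,5-bis(methoxymethoxy)-2-[(4-methylphenyl)sulfonylmethyl]phenol
Conditions: p-TolSO2Na, AcOH, THF/H2O, rt
Reagents that add atoms: sodium 4-methylbenzenesulfinate, [Na+].Cc1ccc(cc1)S(=O)[O-]
Why: Weak acid should release the stabilised benzylic cation from the salicyl alcohol and sulfinate adds through sulfur to give the storable sulfone (SN1-type sulfinate exchange), AcOH being too weak to cleave the MOM ethers.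

Step 4
Reactants: 5 2-methylbut-3-en-2-ol; 6 ethyl vinyl ether
Product: 8 5-methylhex-4-enal, via allyl vinyl ether 7 (not isolated)
Conditions: H3PO4 (cat.), excess 6, sealed vessel, 150 °C
Reagents that add atoms: none
Why: Acid-catalysed transvinylation gives the allyl vinyl ether, which on heating undergoes a chair-like [3,3] Claisen rearrangement to the γ,δ-unsaturated aldehyde.

Step 5
Reactants: 4 3,5-bis(methoxymethoxy)-2-[(4-methylphenyl)sulfonylmethyl]phenol; 8 5-methylhex-4-enal (2.5 equiv)
Product: 12 (3R)-5,7-bis(methoxymethoxy)-3-(3-methylbut-2-en-1-yl)-3,4-dihydro-2H-chromen-2-ol (both C2 epimers), via ortho-quinone methide 9 (not isolated), via enamine 10 (not isolated), via hydroxy aldehyde 11 (not isolated)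
Conditions: (S)-2-[diphenyl(trimethylsilyloxy)methyl]pyrrolidine (20 mol %), Na2CO3 (aq), CH2Cl2, 0 °C → rt
Reagents that add atoms: none
Why: Carbonate deprotonates the phenol of 4 and 1,4-elimination of sulfinate releases ortho-quinone methide 9, while the pyrrolidine condenses with 8 to the E-enamine 10; the enamine β-carbon adds to the exocyclic CH2 of 9, which rearomatises ring A and forms C1''–C2'', and hydrolysis of the iminium ion gives aldehyde 11. The closest known reaction type is the secondary-amine-catalysed formal [4+2] addition of aldehydes to ortho-quinone methides generated in situ from 2-(sulfonylalkyl)phenols, which gives chroman-2-ols. The ring closes by 6-exo-trig hemiacetalisation of the phenol oxygen onto the aldehyde carbon (O–C3''); a concerted inverse-demand hetero-Diels–Alder path followed by loss of the amine would end in the same lactol. C2'' is set by the catalyst: the diphenyl(trimethylsilyloxy)methyl group of the (S)-pyrrolidine shields the Re face of the s-trans E-enamine, so 9 should be attacked from the Si face, which corresponds to the (R) centre required. The step needs the enamine to outrun self-condensation of 9 and N-alkylation of the catalyst, which is secured by slow release of 9 from the sulfone, the excess of 8 and the hindered catalyst nitrogen; the two alkoxy donors also make 9 longer-lived, at the cost of lower electrophilicity. Regiochemistry is fixed because only one phenol is free next to the sulfonylmethyl carbon, the prenyl alkene is inert, and lactol closure shields the new α-centre from enolisation.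

Step 6
Reactants: 12 (3R)-5,7-bis(methoxymethoxy)-3-(3-methylbut-2-en-1-yl)-3,4-dihydro-2H-chromen-2-ol
Product: 13 (3R)-3-{[2-hydroxy-4,6-bis(methoxymethoxy)phenyl]methyl}-6-methylhept-5-en-2-ol (both C2 epimers)
Conditions: MeMgBr (3.5 equiv), THF, −78 → 0 °C; NH4Cl (aq)
Reagents that add atoms: methylmagnesium bromide, C[Mg]Br
Why: The Grignard reagent deprotonates the lactol and adds to the ring-opened magnesium phenoxide aldehyde faster than the α-centre can enolise (Grignard 1,2-addition), the new carbinol centre being formed unselectively and erased in step 8.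

Step 7
Reactants: 13 (3R)-3-{[2-hydroxy-4,6-bis(methoxymethoxy)phenyl]methyl}-6-methylhept-5-en-2-ol
Product: 14 (3R)-3-{[2,4-bis(methoxymethoxy)-6-(triisopropylsilyloxy)phenyl]methyl}-6-methylhept-5-en-2-ol (both C2 epimers)
Conditions: TIPSCl, imidazole, DMF, rt
Reagents that add atoms: chlorotri(propan-2-yl)silane, CC(C)[Si](Cl)(C(C)C)C(C)C
Why: The hindered chlorosilane should silylate the acidic phenol and not the secondary alcohol (selective O-silylation), which marks the future O1 and protects the electron-rich phenol during the oxidation.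

Step 8
Reactants: 14 (3R)-3-{[2,4-bis(methoxymethoxy)-6-(triisopropylsilyloxy)phenyl]methyl}-6-methylhept-5-en-2-ol
Product: 15 (3R)-3-{[2,4-bis(methoxymethoxy)-6-(triisopropylsilyloxy)phenyl]methyl}-6-methylhept-5-en-2-one
Conditions: Dess–Martin periodinane, pyridine, CH2Cl2, 0 °C → rt
Reagents that add atoms: none
Why: Dess–Martin oxidation converts the secondary alcohol into the methyl ketone under buffered, non-enolising conditions, so the adjacent centre C2'' should keep its configuration.

Step 9
Reactants: 15 (3R)-3-{[2,4-bis(methoxymethoxy)-6-(triisopropylsilyloxy)phenyl]methyl}-6-methylhept-5-en-2-one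
Product: 16 {3,5-bis(methoxymethoxy)-2-[(2R)-5-methyl-2-(prop-1-en-2-yl)hex-4-en-1-yl]phenoxy}tri(propan-2-yl)silane
Conditions: Ph3PCH3Br (1.5 equiv), KOtBu (1.4 equiv), THF, 0 °C → rt
Reagents that add atoms: methyltriphenylphosphonium bromide, C[P+](c1ccccc1)(c1ccccc1)c1ccccc1.[Br-]
Why: Wittig methylenation with the non-stabilised ylide, with base as the limiting component, gives the isopropenyl group, and any reversible deprotonation should take place at the methyl group and not at C2''.

Step 10
Reactants: 16 {3,5-bis(methoxymethoxy)-2-[(2R)-5-methyl-2-(prop-1-en-2-yl)hex-4-en-1-yl]phenoxy}tri(propan-2-yl)silane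
Product: 18 (2S,3R)-3-{[2,4-bis(methoxymethoxy)-6-(triisopropylsilyloxy)phenyl]methyl}-2,6-dimethylhept-5-en-1-ol, via pinacol boronate 17 (not isolated)
Conditions: CuCl (5 mol %), (R)-5,5′-bis[bis(3,5-di-tert-butyl-4-methoxyphenyl)phosphino]-4,4′-bi-1,3-benzodioxole (6 mol %), KOtBu (10 mol %), HBpin, toluene, rt; then NaBO3·4H2O, THF/H2O, rt
Reagents that add atoms: pinacolborane, CC1(C)OBOC1(C)C; sodium perborate, [Na+].[Na+].O[B-]1(O)OO[B-](O)(O)OO1
Why: Copper-catalysed asymmetric hydroboration of the 1,1-disubstituted alkene places boron on the terminal carbon and perborate oxidises the boronate with retention, the bisphosphine choosing the alkene face (methyl against the branched C2'' substituent) to set C3'' as (S), while the trisubstituted prenyl alkene should not insert.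

Step 11
Reactants: 18 (2S,3R)-3-{[2,4-bis(methoxymethoxy)-6-(triisopropylsilyloxy)phenyl]methyl}-2,6-dimethylhept-5-en-1-ol
Product: 19 (2S,3R)-3-{[2-hydroxy-4,6-bis(methoxymethoxy)phenyl]methyl}-2,6-dimethylhept-5-en-1-ol
Conditions: Bu4NF, AcOH, THF, 0 °C
Reagents that add atoms: none
Why: Fluoride-mediated desilylation cleaves the aryl silyl ether and leaves the MOM ethers, so only the phenol that is to become O1 is freed.

Step 12
Reactants: 19 (2S,3R)-3-{[2-hydroxy-4,6-bis(methoxymethoxy)phenyl]methyl}-2,6-dimethylhept-5-en-1-ol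
Product: 20 2-hydroxy-3-[(2R,3S)-4-hydroxy-3-methyl-2-(3-methylbut-2-en-1-yl)butyl]-4,6-bis(methoxymethoxy)benzaldehyde
Conditions: MgCl2, Et3N, (CH2O)n, THF, reflux
Reagents that add atoms: formaldehyde (from paraformaldehyde), C=O
Why: Magnesium-mediated ortho-formylation delivers formaldehyde from the magnesium phenoxide to the only free ortho position (the future C4a) and a second formaldehyde oxidises the benzylic alkoxide by hydride transfer, the position between the two MOM ethers not being ortho to the phenoxide.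

Step 13
Reactants: 20 2-hydroxy-3-[(2R,3S)-4-hydroxy-3-methyl-2-(3-methylbut-2-en-1-yl)butyl]-4,6-bis(methoxymethoxy)benzaldehyde
Product: 21 2-(1-hydroxyethyl)-6-[(2R,3S)-4-hydroxy-3-methyl-2-(3-methylbut-2-en-1-yl)butyl]-3,5-bis(methoxymethoxy)phenol (both carbinol epimers)
Conditions: MeMgBr (4 equiv), THF, −40 → 0 °C; NH4Cl (aq); used crude
Reagents that add atoms: methylmagnesium bromide, C[Mg]Br
Why: Excess Grignard reagent deprotonates both hydroxyl groups and adds to the aldehyde (Grignard 1,2-addition) to give a carbinol whose configuration is irrelevant and which, being acid-sensitive, is oxidised without purification.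

Step 14
Reactants: 21 2-(1-hydroxyethyl)-6-[(2R,3S)-4-hydroxy-3-methyl-2-(3-methylbut-2-en-1-yl)butyl]-3,5-bis(methoxymethoxy)phenol
Product: 22 1-{2-hydroxy-3-[(2R,3S)-4-hydroxy-3-methyl-2-(3-methylbut-2-en-1-yl)butyl]-4,6-bis(methoxymethoxy)phenyl}ethan-1-one
Conditions: MnO2 (activated), CH2Cl2, rt
Reagents that add atoms: none
Why: Activated MnO2 oxidises the benzylic alcohol to the hydrogen-bonded o-hydroxyacetophenone and should leave the saturated primary alcohol untouched (chemoselective benzylic oxidation).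

Step 15
Reactants: 23 2,4-dihydroxybenzaldehyde
Product: 24 2,4-bis(methoxymethoxy)benzaldehyde
Conditions: MOMCl, K2CO3, acetone, reflux
Reagents that add atoms: chloromethyl methyl ether, COCCl
Why: Williamson-type alkylation of both phenoxides with MOMCl protects ring B for the basic condensation.

Step 16
Reactants: 22 1-{2-hydroxy-3-[(2R,3S)-4-hydroxy-3-methyl-2-(3-methylbut-2-en-1-yl)butyl]-4,6-bis(methoxymethoxy)phenyl}ethan-1-one; 24 2,4-bis(methoxymethoxy)benzaldehyde
Product: 25 (2E)-3-[2,4-bis(methoxymethoxy)phenyl]-1-{2-hydroxy-3-[(2R,3S)-4-hydroxy-3-methyl-2-(3-methylbut-2-en-1-yl)butyl]-4,6-bis(methoxymethoxy)phenyl}prop-2-en-1-one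
Conditions: KOH, EtOH/H2O, rt
Reagents that add atoms: none
Why: Claisen–Schmidt condensation of the methyl ketone enolate with the non-enolisable aldehyde and E1cB dehydration should give the (E)-chalcone, the MOM ethers and the alcohol being stable to hydroxide.

Step 17
Reactants: 25 (2E)-3-[2,4-bis(methoxymethoxy)phenyl]-1-{2-hydroxy-3-[(2R,3S)-4-hydroxy-3-methyl-2-(3-methylbut-2-en-1-yl)butyl]-4,6-bis(methoxymethoxy)phenyl}prop-2-en-1-one
Product: 26 (2S)-2-[2,4-bis(methoxymethoxy)phenyl]-8-[(2R,3S)-4-hydroxy-3-methyl-2-(3-methylbut-2-en-1-yl)butyl]-5,7-bis(methoxymethoxy)-2,3-dihydro-4H-chromen-4-one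
Conditions: 9-epi-quinidine- or 9-epi-quinine-derived N-[3,5-bis(trifluoromethyl)phenyl]thiourea (20 mol %, the pseudoenantiomer that leads to the (2S)-flavanone), toluene, rt
Reagents that add atoms: none
Why: In this asymmetric intramolecular oxa-Michael addition (6-endo-trig) the quinuclidine of the bifunctional catalyst deprotonates the single free phenol and the thiourea binds the enone carbonyl, so the phenoxide should add to one face of the β-carbon and set C2 as (S), and because only O1 is free ring C closes towards C8a to give the 8-substituted flavanone.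

Step 18
Reactants: 26 (2S)-2-[2,4-bis(methoxymethoxy)phenyl]-8-[(2R,3S)-4-hydroxy-3-methyl-2-(3-methylbut-2-en-1-yl)butyl]-5,7-bis(methoxymethoxy)-2,3-dihydro-4H-chromen-4-one
Product: 27 (2S)-2-(2,4-dihydroxyphenyl)-5,7-dihydroxy-8-[(2R,3S)-4-hydroxy-3-methyl-2-(3-methylbut-2-en-1-yl)butyl]-2,3-dihydro-4H-chromen-4-one (CNP0262638.1)
Conditions: HCl (3 M aq)/MeOH, rt
Reagents that add atoms: none
Why: Acid-catalysed acetal exchange with methanol removes the four MOM groups at room temperature, conditions chosen to be mild enough that the prenyl alkene, the primary alcohol and the acid-labile benzylic C2 centre should survive.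

## Compound list

1 | 2,4,6-trihydroxybenzaldehyde | O=Cc1c(O)cc(O)cc1O | starting material
2 | 2-hydroxy-4,6-bis(methoxymethoxy)benzaldehyde | O=Cc1c(O)cc(OCOC)cc1OCOC | intermediate
3 | 2-(hydroxymethyl)-3,5-bis(methoxymethoxy)phenol | OCc1c(O)cc(OCOC)cc1OCOC | intermediate
4 | 3,5-bis(methoxymethoxy)-2-[(4-methylphenyl)sulfonylmethyl]phenol | Cc1ccc(cc1)S(=O)(=O)Cc1c(O)cc(OCOC)cc1OCOC | intermediate
5 | 2-methylbut-3-en-2-ol | CC(C)(O)C=C | starting material
6 | ethyl vinyl ether | C=COCC | starting material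
7 | 3-(ethenyloxy)-3-methylbut-1-ene | C=COC(C)(C)C=C | intermediate
8 | 5-methylhex-4-enal | CC(C)=CCCC=O | intermediate
9 | 3,5-bis(methoxymethoxy)-6-methylidenecyclohexa-2,4-dien-1-one | C=C1C(=O)C=C(OCOC)C=C1OCOC | intermediate
10 | (2S)-2-[diphenyl(trimethylsilyloxy)methyl]-1-[(1E)-5-methylhexa-1,4-dien-1-yl]pyrrolidine | CC(C)=CC/C=C/N1CCC[C@H]1C(c1ccccc1)(c1ccccc1)O[Si](C)(C)C | intermediate
11 | (2R)-2-{[2-hydroxy-4,6-bis(methoxymethoxy)phenyl]methyl}-5-methylhex-4-enal | CC(C)=CC[C@H](Cc1c(O)cc(OCOC)cc1OCOC)C=O | intermediate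
12 | (3R)-5,7-bis(methoxymethoxy)-3-(3-methylbut-2-en-1-yl)-3,4-dihydro-2H-chromen-2-ol, both C2 epimers | CC(C)=CC[C@@H]1Cc2c(OCOC)cc(OCOC)cc2OC1O | intermediate
13 | (3R)-3-{[2-hydroxy-4,6-bis(methoxymethoxy)phenyl]methyl}-6-methylhept-5-en-2-ol, both C2 epimers | CC(C)=CC[C@H](Cc1c(O)cc(OCOC)cc1OCOC)C(C)O | intermediate
14 | (3R)-3-{[2,4-bis(methoxymethoxy)-6-(triisopropylsilyloxy)phenyl]methyl}-6-methylhept-5-en-2-ol, both C2 epimers | CC(C)=CC[C@H](Cc1c(O[Si](C(C)C)(C(C)C)C(C)C)cc(OCOC)cc1OCOC)C(C)O | intermediate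
15 | (3R)-3-{[2,4-bis(methoxymethoxy)-6-(triisopropylsilyloxy)phenyl]methyl}-6-methylhept-5-en-2-one | CC(C)=CC[C@H](Cc1c(O[Si](C(C)C)(C(C)C)C(C)C)cc(OCOC)cc1OCOC)C(C)=O | intermediate
16 | {3,5-bis(methoxymethoxy)-2-[(2R)-5-methyl-2-(prop-1-en-2-yl)hex-4-en-1-yl]phenoxy}tri(propan-2-yl)silane | CC(C)=CC[C@H](Cc1c(O[Si](C(C)C)(C(C)C)C(C)C)cc(OCOC)cc1OCOC)C(C)=C | intermediate
17 | 2-[(2R,3R)-3-{[2,4-bis(methoxymethoxy)-6-(triisopropylsilyloxy)phenyl]methyl}-2,6-dimethylhept-5-en-1-yl]-4,4,5,5-tetramethyl-1,3,2-dioxaborolane | CC(C)=CC[C@H](Cc1c(O[Si](C(C)C)(C(C)C)C(C)C)cc(OCOC)cc1OCOC)[C@H](C)CB1OC(C)(C)C(C)(C)O1 | intermediate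
18 | (2S,3R)-3-{[2,4-bis(methoxymethoxy)-6-(triisopropylsilyloxy)phenyl]methyl}-2,6-dimethylhept-5-en-1-ol | CC(C)=CC[C@H](Cc1c(O[Si](C(C)C)(C(C)C)C(C)C)cc(OCOC)cc1OCOC)[C@H](C)CO | intermediate
19 | (2S,3R)-3-{[2-hydroxy-4,6-bis(methoxymethoxy)phenyl]methyl}-2,6-dimethylhept-5-en-1-ol | CC(C)=CC[C@H](Cc1c(O)cc(OCOC)cc1OCOC)[C@H](C)CO | intermediate
20 | 2-hydroxy-3-[(2R,3S)-4-hydroxy-3-methyl-2-(3-methylbut-2-en-1-yl)butyl]-4,6-bis(methoxymethoxy)benzaldehyde | CC(C)=CC[C@H](Cc1c(O)c(C=O)c(OCOC)cc1OCOC)[C@H](C)CO | intermediate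
21 | 2-(1-hydroxyethyl)-6-[(2R,3S)-4-hydroxy-3-methyl-2-(3-methylbut-2-en-1-yl)butyl]-3,5-bis(methoxymethoxy)phenol, both carbinol epimers | CC(C)=CC[C@H](Cc1c(O)c(C(C)O)c(OCOC)cc1OCOC)[C@H](C)CO | intermediate
22 | 1-{2-hydroxy-3-[(2R,3S)-4-hydroxy-3-methyl-2-(3-methylbut-2-en-1-yl)butyl]-4,6-bis(methoxymethoxy)phenyl}ethan-1-one | CC(C)=CC[C@H](Cc1c(O)c(C(C)=O)c(OCOC)cc1OCOC)[C@H](C)CO | intermediate
23 | 2,4-dihydroxybenzaldehyde | O=Cc1ccc(O)cc1O | starting material
24 | 2,4-bis(methoxymethoxy)benzaldehyde | COCOc1ccc(C=O)c(OCOC)c1 | intermediate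
25 | (2E)-3-[2,4-bis(methoxymethoxy)phenyl]-1-{2-hydroxy-3-[(2R,3S)-4-hydroxy-3-methyl-2-(3-methylbut-2-en-1-yl)butyl]-4,6-bis(methoxymethoxy)phenyl}prop-2-en-1-one | CC(C)=CC[C@H](Cc1c(O)c(C(=O)/C=C/c2ccc(OCOC)cc2OCOC)c(OCOC)cc1OCOC)[C@H](C)CO | intermediate
26 | (2S)-2-[2,4-bis(methoxymethoxy)phenyl]-8-[(2R,3S)-4-hydroxy-3-methyl-2-(3-methylbut-2-en-1-yl)butyl]-5,7-bis(methoxymethoxy)-2,3-dihydro-4H-chromen-4-one | CC(C)=CC[C@H](Cc1c(OCOC)cc(OCOC)c2c1O[C@H](c1ccc(OCOC)cc1OCOC)CC2=O)[C@H](C)CO | intermediate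
27 | (2S)-2-(2,4-dihydroxyphenyl)-5,7-dihydroxy-8-[(2R,3S)-4-hydroxy-3-methyl-2-(3-methylbut-2-en-1-yl)butyl]-2,3-dihydro-4H-chromen-4-one | CC(C)=CC[C@H](Cc1c(O)cc(O)c2c1O[C@H](c1ccc(O)cc1O)CC2=O)[C@H](C)CO | target

## Step count and risks

Total steps: 18. Longest linear sequence: 16 steps (steps 1–3, 5–14, 16–18).

**Step 5 (key step).** The quinone methide may dimerise or alkylate the catalyst nitrogen faster than the enamine adds, and shielding of the enamine face may be incomplete, which would lower the optical purity at C2''. The fallback sets out from 2 and comes back to the route at 15; it builds C2'' by auxiliary-controlled enolate alkylation instead.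
- Silylation of 2 (TIPSCl, imidazole, DMF) would give the silyl-protected aldehyde F1.
- Horner–Wadsworth–Emmons olefination with diethyl {2-[(4R)-4-benzyl-2-oxo-1,3-oxazolidin-3-yl]-2-oxoethyl}phosphonate (LiCl, iPr2NEt, MeCN) would give the (E)-N-enoyl oxazolidinone F2.
- Hydrogenation (H2, Pd/C, EtOAc) would give the saturated imide F3.
- Alkylation of its sodium Z-enolate (NaN(SiMe3)2, THF, −78 °C) with 1-bromo-3-methylbut-2-ene, from the face opposite the benzyl group, would give the (2R)-prenylated imide F4.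
- Transamination (AlMe3, MeNHOMe·HCl, CH2Cl2) would give the N-methoxy-N-methylamide F5.
- MeMgBr would convert F5 into ketone 15.

**Step 17.** The oxa-Michael closure is reversible and the catalyst may discriminate the enone faces poorly, so that the C2 epimer forms alongside 26 or the selectivity erodes with time. The fallback sets out from 25 and comes back at 26; it gives up catalyst control.
- Thermodynamic closure (NaOAc, EtOH, reflux) would give 26 together with the (2R)-epimer flavanone F9.
- The two are diastereomers and would be separated by preparative HPLC.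
- F9 would be re-opened to 25 (KOH, EtOH) and cyclised again.

**Step 10.** The two substituents on C2'' are of similar size, so the substrate gives no help and the ligand alone must distinguish the alkene faces; facial selectivity may be poor, and the hindered alkene may insert slowly. The fallback sets out from 15 and comes back at 18; it sets C3'' by hydroxyl-directed hydrogenation.
- Kinetic enolisation of 15 at the methyl group (KN(SiMe3)2, PhNTf2, THF, −78 °C) would give the enol triflate F6.
- Methoxycarbonylation (Pd(OAc)2, 1,3-bis(diphenylphosphino)propane, CO, MeOH, Et3N, DMF) would give the 2-substituted acrylate F7.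
- Reduction with i-Bu2AlH (CH2Cl2, −78 °C) would give the allylic alcohol F8.
- Hydrogenation with Ru(OAc)2[2,2′-bis(diphenylphosphino)-1,1′-binaphthyl] (antipode chosen for the (S) centre) under H2 in MeOH should reduce only the allylic alkene and give 18.

## Further compounds

F1 | step 5 | 2,4-bis(methoxymethoxy)-6-(triisopropylsilyloxy)benzaldehyde | O=Cc1c(O[Si](C(C)C)(C(C)C)C(C)C)cc(OCOC)cc1OCOC
F2 | step 5 | (4R)-4-benzyl-3-[(2E)-3-{2,4-bis(methoxymethoxy)-6-(triisopropylsilyloxy)phenyl}prop-2-enoyl]-1,3-oxazolidin-2-one | O=C(/C=C/c1c(O[Si](C(C)C)(C(C)C)C(C)C)cc(OCOC)cc1OCOC)N1[C@H](Cc2ccccc2)COC1=O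
F3 | step 5 | (4R)-4-benzyl-3-(3-{2,4-bis(methoxymethoxy)-6-(triisopropylsilyloxy)phenyl}propanoyl)-1,3-oxazolidin-2-one | O=C(CCc1c(O[Si](C(C)C)(C(C)C)C(C)C)cc(OCOC)cc1OCOC)N1[C@H](Cc2ccccc2)COC1=O
F4 | step 5 | (4R)-4-benzyl-3-[(2R)-2-{[2,4-bis(methoxymethoxy)-6-(triisopropylsilyloxy)phenyl]methyl}-5-methylhex-4-enoyl]-1,3-oxazolidin-2-one | CC(C)=CC[C@H](Cc1c(O[Si](C(C)C)(C(C)C)C(C)C)cc(OCOC)cc1OCOC)C(=O)N1[C@H](Cc2ccccc2)COC1=O
F5 | step 5 | (2R)-2-{[2,4-bis(methoxymethoxy)-6-(triisopropylsilyloxy)phenyl]methyl}-N-methoxy-N,5-dimethylhex-4-enamide | CC(C)=CC[C@H](Cc1c(O[Si](C(C)C)(C(C)C)C(C)C)cc(OCOC)cc1OCOC)C(=O)N(C)OC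
F6 | step 10 | (3R)-3-{[2,4-bis(methoxymethoxy)-6-(triisopropylsilyloxy)phenyl]methyl}-6-methylhepta-1,5-dien-2-yl trifluoromethanesulfonate | CC(C)=CC[C@H](Cc1c(O[Si](C(C)C)(C(C)C)C(C)C)cc(OCOC)cc1OCOC)C(=C)OS(=O)(=O)C(F)(F)F
F7 | step 10 | methyl (3R)-3-{[2,4-bis(methoxymethoxy)-6-(triisopropylsilyloxy)phenyl]methyl}-6-methyl-2-methylidenehept-5-enoate | CC(C)=CC[C@H](Cc1c(O[Si](C(C)C)(C(C)C)C(C)C)cc(OCOC)cc1OCOC)C(=C)C(=O)OC
F8 | step 10 | (3R)-3-{[2,4-bis(methoxymethoxy)-6-(triisopropylsilyloxy)phenyl]methyl}-6-methyl-2-methylidenehept-5-en-1-ol | CC(C)=CC[C@H](Cc1c(O[Si](C(C)C)(C(C)C)C(C)C)cc(OCOC)cc1OCOC)C(=C)CO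
F9 | step 17 | (2R)-2-[2,4-bis(methoxymethoxy)phenyl]-8-[(2R,3S)-4-hydroxy-3-methyl-2-(3-methylbut-2-en-1-yl)butyl]-5,7-bis(methoxymethoxy)-2,3-dihydro-4H-chromen-4-one | CC(C)=CC[C@H](Cc1c(OCOC)cc(OCOC)c2c1O[C@@H](c1ccc(OCOC)cc1OCOC)CC2=O)[C@H](C)CO
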